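Which flask ends with more target: teal, fed cold and then warmed, or amber, warm throughout and fed slowly?

common to all: substrate 0.14 M

| flask | reagent | free catalyst | temperature | remark | time |
|---|---|---|---|---|---|
| delta | 0.182 M (fed, over 1.0 h) | 0.49 mM | −28 °C | run made earlier |  |
| zeta | 0.182 M (fed, over 1.0 h) | 0.48 mM | 0 °C | run made earlier |  |
| theta | 0.182 M (fed, over 1.0 h) | 0.71 mM | −28 °C | run made earlier |  |
| teal | 0.182 M (fed, over 1.0 h) | 0.70 mM |  | at −40 °C until 1.0 h, from then on at 10 °C | 2.0 h |
| amber | 0.182 M (fed, over 4.0 h) | 0.40 mM |  | at 10 °C throughout | 2.0 h |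

| run | time / min | target / % | substrate / % |
|---|---|---|---|
| delta | 12.0 | 4.4 | 94.5 |
| delta | 20.0 | 11.3 | 89.2 |
| delta | 30.0 | 17.6 | 82.7 |
| delta | 40.0 | 24.4 | 76.1 |
| zeta | 0.833 | 0 | 99.2 |
| zeta | 2.00 | 0 | 99.8 |
| zeta | 6.00 | 1.1 | 99.3 |
| zeta | 12.0 | 3.0 | 95.5 |
| theta | 6.00 | 2.3 | 95.8 |
| theta | 15.0 | 10.6 | 88.3 |
| theta | 30.0 | 24.6 | 76.2 |
| theta | 40.0 | 32.7 | 67.0 |

(standard deviation of a reading: 0.5 percentage points)

- the winner by amount of target, in percent of the substrate charged; "neither" if no more than 2 percentage points parts them (teal / amber / neither)
- how much target is there at the end, in percent of the substrate charged: teal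
- how much target is there at the end, in percent of the substrate charged: amber

- percentages count the whole charge, also what has not yet gone in

**Bench rule.** A dosed flask is usually expected to keep pace with its feed, one target for each reagent delivered, so a ratio of one is the zero of the scale. In zeta at 12.0 min, 0.0364 M of reagent has gone in and 0.00420 M of target stands, a pace of 0.115. Delta reads 0.282 at 40.0 min. Both lie below one, so the rule stops here: reagent piles up.

**Warm constant.** Delta and theta run as straight lines, but zeta at 0 °C bends upward, growing by a factor of 2.73 from 6.00 min to 12.0 min, as a reading. This reckoning takes zeta's target to follow the reagent standing. That gives the warm clearing constant, target made per catalyst, per standing reagent, per hour: 2400 /M/h. Multiplied by the catalyst, it is a pseudo-first-order clearing rate for reagent.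

**Own reckoning.** This reckoning carries the constant unchanged to 10 °C. With amber's own catalyst and amber's own feed of 0.182 M over 4.0 h, a steady inflow against that clearing gives 36.1% target at 2.0 h. On the same estimate, teal clears 81.4% of its standing reagent in the warm hour. Its charge is 130% of the substrate, so this estimate puts teal's target at the whole substrate charge, and teal comes first.

**The forecast.** It gave 78% for teal, 35% for amber and teal as winner: “Teal should win under either reading.” The reckoning here lies near it on amber and above it on teal.

**The result.** Teal ends at 80.4% and amber at 25.4%, so teal wins.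

    substrate + free catalyst → catalyst intermediate A (k = 1400 /M/h, Ea = 42.0 kJ/mol)
    catalyst intermediate A ⇌ catalyst intermediate B (K = 1.40, k = 1600 /h, Ea = 53.0 kJ/mol, ΔH = −81.0 kJ/mol)
    reagent + catalyst intermediate B → catalyst intermediate C (k = 43000 /M/h, Ea = 40.0 kJ/mol)
    catalyst intermediate C → by-product + catalyst intermediate D (k = 37.0 /h, Ea = 68.0 kJ/mol)
    catalyst intermediate D → free catalyst + target (k = 220 /h, Ea = 68.0 kJ/mol)
    free catalyst → spent catalyst (k = 0.00180 /h, Ea = 90.0 kJ/mol)
    (constants at −40 °C)

**Amber's reagent.** At the end, amber holds 90.8% of its catalyst as catalyst intermediate A, the resting state. The reckoning left 22.2% of amber's reagent charge standing, and the flask holds 30%. The warm constant holds no substrate term, so the reckoning gives a flask like amber but with 0.24 M of substrate the same molar target as amber. That flask ends at 15.0% of its substrate charge, 0.0360 M against amber's 0.0355 M.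

The runs come from a simulation for substances that don't exist; the scatter is artificial.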